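## Retrosynthetic overview

1. The target comes from hydrogenolysis of 21 benzyl ethers, preceded by threefold 3-O-esterification of dodeca-O-benzyl procyanidin C1 with tri-O-benzylgallic acid.
2. The protected trimer comes from a 4β→8 Friedel–Crafts-type coupling: the C4 cation of a de novo top-unit flavan-3,4-diol attacks C8 of the upper unit of octa-O-benzyl procyanidin B2. That dimer is made in three steps from (−)-epicatechin, which supplies C2/C3 of the middle and bottom units; C4 of the middle unit follows by relay.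
3. The top unit comes from a one-flask annulation of the enol silane of a 2-fluoro-4,6-bis(benzyloxy)phenyl α-alkoxy ketone (ring A) with 3,4-bis(benzyloxy)benzaldehyde (ring B). A catalytic enantioselective Mukaiyama aldol makes C2–C3 and both stereocentres; a fluoride-chain SNAr makes O1–C8a and closes ring C as a 2,3-cis chroman-4-one.
4. Enabling feature: in ring C of the top unit, O1 is bonded to C8a of ring A, ortho to C4, and C4 is the benzylic carbon that must later be the cationic interflavan carbon. At the ketone level, C4=O makes the oxygen-bearing C3 an enolisable aldol donor towards the ring B aldehyde carbon (C2) and activates C8a–F for substitution by the new C2 oxygen. The carbonyl is then reduced and ionised, so C4 is set by relay from C3.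
5. Ring order: rings A and B of every unit are bought as arenes; ring C of the top unit is the only ring formed (key step); the other two C rings come intact from epicatechin.

Key step: step 5

Assumption: the (2S,3S)-tartrate-derived acyloxyborane is taken to shield the Re face of the bound aryl aldehyde (Si-face attack gives 2R); if a model aldol shows the opposite sense, the (2R,3R)-catalyst is used and nothing else changes.

## Route

Step 1
Reactants: 1 1,3,5-trifluorobenzene; 2 benzyl alcohol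
Product: 3 1,3-bis(benzyloxy)-5-fluorobenzene
Conditions: BnOH (2.1 equiv), NaH (2.2 equiv), NMP, 0 → 100 °C
Reagents that add atoms: benzyl alcohol (second equivalent of 2), OCc1ccccc1
Why: Double nucleophilic aromatic substitution (SNAr) in which two equivalents of benzyloxide displace two of the three mutually meta fluorides; each fluoride replaced by the less electron-withdrawing benzyloxy group slows the next displacement, so the third fluoride is kept, and no stereocentre is formed.

Step 2
Reactants: 4 4-methoxybenzyl alcohol; 5 2-chloro-N-methoxy-N-methylacetamide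
Product: 6 N-methoxy-N-methyl-2-[(4-methoxybenzyl)oxy]acetamide
Conditions: NaH, THF, 0 °C; then 5, 0 °C → rt
Reagents that add atoms: none
Why: Williamson ether synthesis in which the alkoxide of 4 displaces the activated α-chloride of 5 by SN2 faster than it attacks the N-methoxy-N-methyl amide carbonyl; no stereocentre is formed.

Step 3
Reactants: 3 1,3-bis(benzyloxy)-5-fluorobenzene; 6 N-methoxy-N-methyl-2-[(4-methoxybenzyl)oxy]acetamide
Product: 9 1-[2,4-bis(benzyloxy)-6-fluorophenyl]-2-[(4-methoxybenzyl)oxy]ethan-1-one, via aryllithium 7 (not isolated), via tetrahedral lithium adduct 8 (not isolated)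
Conditions: n-BuLi (1.05 equiv), THF, −78 °C, 1 h; then 6, −78 → −40 °C; aq. NH4Cl
Reagents that add atoms: none
Why: Directed ortho-metalation followed by Weinreb ketone synthesis: the ring hydrogen flanked by fluorine and a benzyloxy group is the most acidic and is removed at −78 °C (below the temperature of LiF loss), and the aryllithium adds only once because the chelated tetrahedral adduct survives until the quench; no stereocentre is formed.

Step 4
Reactants: 9 1-[2,4-bis(benzyloxy)-6-fluorophenyl]-2-[(4-methoxybenzyl)oxy]ethan-1-one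
Product: 10 (Z)-({1-[2,4-bis(benzyloxy)-6-fluorophenyl]-2-[(4-methoxybenzyl)oxy]ethenyl}oxy)trimethylsilane
Conditions: Me3SiOSO2CF3 (1.2 equiv), Et3N (1.5 equiv), CH2Cl2, 0 °C; pentane, cold aq. NaHCO3; used crude
Reagents that add atoms: trimethylsilyl trifluoromethanesulfonate, C[Si](C)(C)OS(=O)(=O)C(F)(F)F
Why: Soft enolisation and O-silylation of the α-alkoxy aryl ketone gives the silyl enol ether, expected as the Z isomer, although the geometry is not critical for step 5; no stereocentre is formed.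

Step 5
Reactants: 10 (Z)-({1-[2,4-bis(benzyloxy)-6-fluorophenyl]-2-[(4-methoxybenzyl)oxy]ethenyl}oxy)trimethylsilane; 11 3,4-bis(benzyloxy)benzaldehyde
Product: 13 (2R,3S)-5,7-bis(benzyloxy)-2-[3,4-bis(benzyloxy)phenyl]-3-[(4-methoxybenzyl)oxy]chroman-4-one (2,3-cis), via syn silyl aldol 12 (not isolated)
Conditions: 11 (1.1 equiv), acyloxyborane catalyst from (2S,3S)-2-O-(2,6-diisopropoxybenzoyl)tartaric acid (known ligand, from (2S,3S)-tartaric acid) and BH3·THF (20 mol %), EtCN, −78 °C; then Bu4N[Ph3SiF2] (0.5 equiv), THF, −78 → −20 °C; pH 7 buffer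
Reagents that add atoms: none
Why: Proposed new method: a chiral acyloxyborane-catalysed Mukaiyama aldol is merged in one flask with a fluoride-chain desilylative SNAr, a combination without direct precedent; the closest known reaction types are the syn-selective acyloxyborane-catalysed aldol of aryl ketone enol silanes with aromatic aldehydes, fluoride-catalysed etherification of aryl fluorides with silyl ethers, and base-mediated aldol/SNAr annulations of 2-fluoroaryl ketones. The boron Lewis acid binds aldehyde 11, enol silane 10 attacks through its α-alkoxy carbon (C3) in an open antiperiplanar transition state to form C2–C3 with silyl transfer to the new oxygen (12), then fluoride cleaves the O–Si bond, the C2 alkoxide adds to C8a (the fluorine-bearing carbon ortho to the C4 acyl group), and loss of fluoride from the Meisenheimer complex forms O1–C8a and returns the fluoride that desilylates the next molecule. Ring C closes by a 6-exo-trig addition–elimination on the arene. C2 is set by the catalyst, which is expected to expose the Si face of the bound aldehyde, and C3 is set relative to C2 by the open transition state that gives the syn aldol whatever the enol geometry; syn-12 maps onto the 2,3-cis chromanone. The step needs arylation of O1 and not O3, a single site of substitution, and no retro-aldol or C3 epimerisation: O3 is capped as its 4-methoxybenzyl ether, the only C–F bond is the one ortho to the activating ketone, and the chain mechanism keeps alkoxide and fluoride at catalytic concentration while ortho-acyl activation makes ring closure the fastest fate of the alkoxide.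

Step 6
Reactants: 13 (2R,3S)-5,7-bis(benzyloxy)-2-[3,4-bis(benzyloxy)phenyl]-3-[(4-methoxybenzyl)oxy]chroman-4-one
Product: 14 (2R,3S)-5,7-bis(benzyloxy)-2-[3,4-bis(benzyloxy)phenyl]-3-hydroxychroman-4-one (2,3-cis)
Conditions: DDQ (1.3 equiv), CH2Cl2/pH 7 phosphate buffer 10:1, 0 °C → rt
Reagents that add atoms: none
Why: Oxidative cleavage of the 4-methoxybenzyl ether by DDQ (hydride abstraction, then hydrolysis of the oxocarbenium ion) is selective over the less electron-rich benzyl ethers and runs under neutral buffered conditions that leave the base-sensitive cis α-ketol stereocentres untouched.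

Step 7
Reactants: 14 (2R,3S)-5,7-bis(benzyloxy)-2-[3,4-bis(benzyloxy)phenyl]-3-hydroxychroman-4-one
Product: 15 5,7,3',4'-tetra-O-benzyl-4α-hydroxy-(−)-epicatechin (2,3-cis; 3,4-cis flavan-3,4-diol)
Conditions: NaBH4, CeCl3·7H2O, MeOH/THF, −40 °C
Reagents that add atoms: none
Why: Luche reduction is fast at low temperature, so C3 should not epimerise; hydride is expected to add anti to the axial C3 hydroxyl to give mainly the 3,4-cis diol, a configuration of no consequence because C4 is ionised in step 11.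

Step 8
Reactants: 16 (−)-epicatechin; 17 benzyl bromide
Product: 18 5,7,3',4'-tetra-O-benzyl-(−)-epicatechin
Conditions: BnBr (4.4 equiv), K2CO3 (5 equiv), DMF, 0 °C → rt, N2
Reagents that add atoms: benzyl bromide (three further equivalents of 17), BrCc1ccccc1.BrCc1ccccc1.BrCc1ccccc1
Why: Fourfold Williamson O-benzylation, in which four equivalents of benzyl bromide alkylate the four phenols that K2CO3 deprotonates while the secondary C3 alcohol stays protonated, leaves the two chiral-pool stereocentres untouched.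

Step 9
Reactants: 18 5,7,3',4'-tetra-O-benzyl-(−)-epicatechin; 19 2-ethoxyethanol
Product: 20 5,7,3',4'-tetra-O-benzyl-4β-(2-ethoxyethoxy)-(−)-epicatechin (2,3-cis; 3,4-trans)
Conditions: DDQ (2 equiv), 2-ethoxyethanol (5 equiv), CH2Cl2, rt
Reagents that add atoms: none
Why: Benzylic C–H oxidation with DDQ: hydride abstraction from C4 (activated by the ring A oxygens) gives a stabilised benzylic cation that 2-ethoxyethanol traps anti to the axial C3 hydroxyl, so the 4β (3,4-trans) ether should form.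

Step 10
Reactants: 20 5,7,3',4'-tetra-O-benzyl-4β-(2-ethoxyethoxy)-(−)-epicatechin; 18 5,7,3',4'-tetra-O-benzyl-(−)-epicatechin
Product: 21 octa-O-benzyl procyanidin B2 [5,7,3',4'-tetra-O-benzylepicatechin-(4β→8)-5,7,3',4'-tetra-O-benzylepicatechin]
Conditions: 18 (4 equiv), Me3SiOSO2CF3 (0.1 equiv), CH2Cl2, −78 °C; Et3N quench; excess 18 recovered
Reagents that add atoms: none
Why: Lewis acid-catalysed Friedel–Crafts-type flavan-4-yl cation arylation: ionisation of the C4 ether gives the benzylic cation, which the most nucleophilic ring A position (C8) of excess 18 attacks anti to the axial C3 hydroxyl, setting the 4β (3,4-trans) interflavan stereocentre by substrate control.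

Step 11
Reactants: 15 5,7,3',4'-tetra-O-benzyl-4α-hydroxy-(−)-epicatechin; 21 octa-O-benzyl procyanidin B2
Product: 22 dodeca-O-benzyl procyanidin C1 {[5,7,3',4'-tetra-O-benzylepicatechin-(4β→8)]2-5,7,3',4'-tetra-O-benzylepicatechin; three free 3-hydroxyls}
Conditions: 21 (2 equiv), Me3SiOSO2CF3 (0.2 equiv), 4 Å MS, CH2Cl2, −78 → −40 °C; Et3N quench; excess 21 recovered
Reagents that add atoms: none
Why: The same Friedel–Crafts-type flavan-4-yl cation arylation with a flavan-3,4-diol as cation precursor: the free C8 of the upper unit of 21 attacks the C4 cation of the top unit from the β face, anti to the axial C3 hydroxyl, so C4 of the top unit is set (4β, 3,4-trans) by relay from C3 and the temporary C4 carbinol stereocentre is erased.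

Step 12
Reactants: 22 dodeca-O-benzyl procyanidin C1; 23 3,4,5-tris(benzyloxy)benzoic acid
Product: 24 dodeca-O-benzyl procyanidin C1 3,3',3''-tris[3,4,5-tris(benzyloxy)benzoate]
Conditions: 23 (6 equiv), DCC (6 equiv), DMAP (1.5 equiv), CH2Cl2, rt → 35 °C
Reagents that add atoms: 3,4,5-tris(benzyloxy)benzoic acid (two further equivalents of 23), OC(=O)c1cc(OCc2ccccc2)c(OCc2ccccc2)c(OCc2ccccc2)c1.OC(=O)c1cc(OCc2ccccc2)c(OCc2ccccc2)c(OCc2ccccc2)c1
Why: Threefold Steglich esterification, in which three equivalents of the acid acylate the three secondary axial 3-hydroxyls, retains the carbinol configurations because only O–acyl bonds are formed.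

Step 13
Reactants: 24 dodeca-O-benzyl procyanidin C1 3,3',3''-tris[3,4,5-tris(benzyloxy)benzoate]
Product: 25 procyanidin C1 3,3',3''-tri-O-gallate
Conditions: H2 (1 atm), Pd(OH)2/C, THF/MeOH/H2O, rt; filtration; lyophilisation
Reagents that add atoms: none
Why: Heterogeneous hydrogenolysis of all twenty-one benzyl ethers over Pd(OH)2/C releases the phenols, while the gallate esters, the interflavan C–C bonds and all eight stereocentres are inert under these neutral conditions.

## Compound list

1 | 1,3,5-trifluorobenzene | Fc1cc(F)cc(F)c1 | starting material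
2 | benzyl alcohol | OCc1ccccc1 | starting material
3 | 1,3-bis(benzyloxy)-5-fluorobenzene | Fc1cc(OCc2ccccc2)cc(OCc2ccccc2)c1 | intermediate
4 | 4-methoxybenzyl alcohol | COc1ccc(CO)cc1 | starting material
5 | 2-chloro-N-methoxy-N-methylacetamide | CON(C)C(=O)CCl | starting material
6 | N-methoxy-N-methyl-2-[(4-methoxybenzyl)oxy]acetamide | CON(C)C(=O)COCc1ccc(OC)cc1 | intermediate
7 | [2,4-bis(benzyloxy)-6-fluorophenyl]lithium (not isolated) | [Li]c1c(F)cc(OCc2ccccc2)cc1OCc1ccccc1 | intermediate
8 | lithium 1-[2,4-bis(benzyloxy)-6-fluorophenyl]-1-[methoxy(methyl)amino]-2-[(4-methoxybenzyl)oxy]ethan-1-olate (tetrahedral adduct, racemic, not isolated) | [Li]OC(COCc1ccc(OC)cc1)(N(C)OC)c1c(F)cc(OCc2ccccc2)cc1OCc1ccccc1 | intermediate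
9 | 1-[2,4-bis(benzyloxy)-6-fluorophenyl]-2-[(4-methoxybenzyl)oxy]ethan-1-one | O=C(COCc1ccc(OC)cc1)c1c(F)cc(OCc2ccccc2)cc1OCc1ccccc1 | intermediate
10 | (Z)-({1-[2,4-bis(benzyloxy)-6-fluorophenyl]-2-[(4-methoxybenzyl)oxy]ethenyl}oxy)trimethylsilane | C[Si](C)(C)O/C(=C\OCc1ccc(OC)cc1)c1c(F)cc(OCc2ccccc2)cc1OCc1ccccc1 | intermediate
11 | 3,4-bis(benzyloxy)benzaldehyde | O=Cc1ccc(OCc2ccccc2)c(OCc2ccccc2)c1 | starting material
12 | (2S,3R)-1-[2,4-bis(benzyloxy)-6-fluorophenyl]-3-[3,4-bis(benzyloxy)phenyl]-2-[(4-methoxybenzyl)oxy]-3-[(trimethylsilyl)oxy]propan-1-one (syn silyl aldol, not isolated) | C[Si](C)(C)O[C@H](c1ccc(OCc2ccccc2)c(OCc2ccccc2)c1)[C@H](OCc1ccc(OC)cc1)C(=O)c1c(F)cc(OCc2ccccc2)cc1OCc1ccccc1 | intermediate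
13 | (2R,3S)-5,7-bis(benzyloxy)-2-[3,4-bis(benzyloxy)phenyl]-3-[(4-methoxybenzyl)oxy]chroman-4-one (2,3-cis) | O=C1c2c(OCc3ccccc3)cc(OCc3ccccc3)cc2O[C@H](c2ccc(OCc3ccccc3)c(OCc3ccccc3)c2)[C@@H]1OCc1ccc(OC)cc1 | intermediate
14 | (2R,3S)-5,7-bis(benzyloxy)-2-[3,4-bis(benzyloxy)phenyl]-3-hydroxychroman-4-one (2,3-cis) | O=C1c2c(OCc3ccccc3)cc(OCc3ccccc3)cc2O[C@H](c2ccc(OCc3ccccc3)c(OCc3ccccc3)c2)[C@@H]1O | intermediate
15 | 5,7,3',4'-tetra-O-benzyl-4α-hydroxy-(−)-epicatechin (2,3-cis, 3,4-cis flavan-3,4-diol) | O[C@@H]1c2c(OCc3ccccc3)cc(OCc3ccccc3)cc2O[C@H](c2ccc(OCc3ccccc3)c(OCc3ccccc3)c2)[C@@H]1O | intermediate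
16 | (−)-epicatechin, (2R,3R) | O[C@@H]1Cc2c(O)cc(O)cc2O[C@@H]1c1ccc(O)c(O)c1 | starting material
17 | benzyl bromide | BrCc1ccccc1 | starting material
18 | 5,7,3',4'-tetra-O-benzyl-(−)-epicatechin, (2R,3R) | O[C@@H]1Cc2c(OCc3ccccc3)cc(OCc3ccccc3)cc2O[C@@H]1c1ccc(OCc2ccccc2)c(OCc2ccccc2)c1 | intermediate
19 | 2-ethoxyethanol | CCOCCO | starting material
20 | 5,7,3',4'-tetra-O-benzyl-4β-(2-ethoxyethoxy)-(−)-epicatechin (2,3-cis, 3,4-trans) | CCOCCO[C@H]1c2c(OCc3ccccc3)cc(OCc3ccccc3)cc2O[C@H](c2ccc(OCc3ccccc3)c(OCc3ccccc3)c2)[C@@H]1O | intermediate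
21 | octa-O-benzyl procyanidin B2: 5,7,3',4'-tetra-O-benzylepicatechin-(4β→8)-5,7,3',4'-tetra-O-benzylepicatechin | O[C@@H]1[C@@H](c2c(OCc3ccccc3)cc(OCc3ccccc3)c3c2O[C@H](c2ccc(OCc4ccccc4)c(OCc4ccccc4)c2)[C@H](O)C3)c2c(OCc3ccccc3)cc(OCc3ccccc3)cc2O[C@@H]1c1ccc(OCc2ccccc2)c(OCc2ccccc2)c1 | intermediate
22 | dodeca-O-benzyl procyanidin C1: [5,7,3',4'-tetra-O-benzylepicatechin-(4β→8)]2-5,7,3',4'-tetra-O-benzylepicatechin | O[C@@H]1[C@@H](c2c(OCc3ccccc3)cc(OCc3ccccc3)c3c2O[C@H](c2ccc(OCc4ccccc4)c(OCc4ccccc4)c2)[C@H](O)C3)c2c(OCc3ccccc3)cc(OCc3ccccc3)c([C@H]3c4c(OCc5ccccc5)cc(OCc5ccccc5)cc4O[C@H](c4ccc(OCc5ccccc5)c(OCc5ccccc5)c4)[C@@H]3O)c2O[C@@H]1c1ccc(OCc2ccccc2)c(OCc2ccccc2)c1 | intermediate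
23 | 3,4,5-tris(benzyloxy)benzoic acid | OC(=O)c1cc(OCc2ccccc2)c(OCc2ccccc2)c(OCc2ccccc2)c1 | starting material
24 | dodeca-O-benzyl procyanidin C1 3,3',3''-tris[3,4,5-tris(benzyloxy)benzoate] | O=C(O[C@@H]1[C@@H](c2c(OCc3ccccc3)cc(OCc3ccccc3)c3c2O[C@H](c2ccc(OCc4ccccc4)c(OCc4ccccc4)c2)[C@H](OC(=O)c2cc(OCc4ccccc4)c(OCc4ccccc4)c(OCc4ccccc4)c2)C3)c2c(OCc3ccccc3)cc(OCc3ccccc3)c([C@H]3c4c(OCc5ccccc5)cc(OCc5ccccc5)cc4O[C@H](c4ccc(OCc5ccccc5)c(OCc5ccccc5)c4)[C@@H]3OC(=O)c3cc(OCc4ccccc4)c(OCc4ccccc4)c(OCc4ccccc4)c3)c2O[C@@H]1c1ccc(OCc2ccccc2)c(OCc2ccccc2)c1)c1cc(OCc2ccccc2)c(OCc2ccccc2)c(OCc2ccccc2)c1 | intermediate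
25 | procyanidin C1 3,3',3''-tri-O-gallate | O=C(O[C@@H]1[C@@H](c2c(O)cc(O)c3c2O[C@H](c2ccc(O)c(O)c2)[C@H](OC(=O)c2cc(O)c(O)c(O)c2)C3)c2c(O)cc(O)c([C@H]3c4c(O)cc(O)cc4O[C@H](c4ccc(O)c(O)c4)[C@@H]3OC(=O)c3cc(O)c(O)c(O)c3)c2O[C@@H]1c1ccc(O)c(O)c1)c1cc(O)c(O)c(O)c1 | target

## Step count and risks

Total step count: 13 (steps 1–7 top unit, steps 8–10 lower dimer, steps 11–13 union and end game).
Longest linear sequence: 9 steps (1, 3, 4, 5, 6, 7, 11, 12, 13).

Steps most likely to fail:

**Step 5 (Proposed new method).** After desilylation the free β-alkoxide may undergo retro-aldol cleavage and unselective re-addition, or fluoride and alkoxide may enolise the product at C3. Either would erode the 2,3-cis relationship and the enantiomeric purity. The open-transition-state aldol may also be less syn-selective with an α-alkoxy enol silane. A small amount of the wrong enantiomer would become a diastereomeric trimer in step 11 and could be removed there.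

The fallback separates the two bond formations and takes the ketone out of the ring-closing step, using known reactions only; it sets out from 10 and returns at 13. The acyloxyborane-catalysed Mukaiyama aldol of 10 with 11 is worked up with dilute HCl to give the free syn aldol (2S,3R)-1-[2,4-bis(benzyloxy)-6-fluorophenyl]-3-[3,4-bis(benzyloxy)phenyl]-3-hydroxy-2-[(4-methoxybenzyl)oxy]propan-1-one F1. Evans–Saksena reduction with Me4N[BH(OAc)3] gives 1-[2,4-bis(benzyloxy)-6-fluorophenyl]-3-[3,4-bis(benzyloxy)phenyl]-2-[(4-methoxybenzyl)oxy]propane-1,3-diol F2; it is expected 1,3-anti, but the new centre is of no consequence. KN(SiMe3)2 in THF/DMF then closes the pyran by alkoxide SNAr on the now unactivated 3,5-dialkoxyfluoroarene, a known type of flavan ring closure in which neither retro-aldol nor C3 epimerisation is possible. This gives 5,7,3',4'-tetra-O-benzyl-4α-hydroxy-3-O-(4-methoxybenzyl)-(−)-epicatechin F3, and buffered Dess–Martin oxidation returns to 13.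

**Step 11.** The C4 cation of 15 may be captured by ring A of a second molecule of 15 or by a C6 position of 21, and the trimer may react again, giving regioisomers and higher oligomers.

The fallback is a blocking-group strategy; it sets out from 15 and returns at 25. NBS in CH2Cl2 at −78 °C brominates C8 of the electrophile, a known selective bromination of 5,7-di-O-benzylflavans, to give 8-bromo-5,7,3',4'-tetra-O-benzyl-4α-hydroxy-(−)-epicatechin F4, whose ring A can no longer act as a nucleophile. Equimolar Lewis acid coupling with 21 gives 8-bromo-dodeca-O-benzyl procyanidin C1 (bromine on the top unit) F5. Steglich esterification with three equivalents of 23 gives 8-bromo-dodeca-O-benzyl procyanidin C1 3,3',3''-tris[3,4,5-tris(benzyloxy)benzoate] F6. Hydrogenolysis over Pd(OH)2/C with Et3N removes the aryl bromide together with the benzyl ethers and gives 25.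

**Step 3.** Metalation may occur between the two benzyloxy groups instead of next to fluorine, or the ortho-fluoroaryllithium may lose LiF to an aryne before it is acylated.

The fallback replaces the carbanion route by electrophilic substitution; it sets out from 3 and returns at 9. Vilsmeier–Haack formylation (POCl3, DMF) para to one benzyloxy group and ortho to fluorine gives 2,4-bis(benzyloxy)-6-fluorobenzaldehyde F7. Addition of [(4-methoxybenzyloxy)methyl]lithium, generated from tributyl{[(4-methoxybenzyl)oxy]methyl}stannane and n-BuLi by tin–lithium exchange, gives 1-[2,4-bis(benzyloxy)-6-fluorophenyl]-2-[(4-methoxybenzyl)oxy]ethan-1-ol F8. Dess–Martin oxidation returns to 9.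

## Further compounds

F1 | step 5 | (2S,3R)-1-[2,4-bis(benzyloxy)-6-fluorophenyl]-3-[3,4-bis(benzyloxy)phenyl]-3-hydroxy-2-[(4-methoxybenzyl)oxy]propan-1-one | O[C@H](c1ccc(OCc2ccccc2)c(OCc2ccccc2)c1)[C@H](OCc1ccc(OC)cc1)C(=O)c1c(F)cc(OCc2ccccc2)cc1OCc1ccccc1
F2 | step 5 | 1-[2,4-bis(benzyloxy)-6-fluorophenyl]-3-[3,4-bis(benzyloxy)phenyl]-2-[(4-methoxybenzyl)oxy]propane-1,3-diol (2,3-syn, 1,3-anti) | O[C@H](c1ccc(OCc2ccccc2)c(OCc2ccccc2)c1)[C@H](OCc1ccc(OC)cc1)[C@H](O)c1c(F)cc(OCc2ccccc2)cc1OCc1ccccc1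
F3 | step 5 | 5,7,3',4'-tetra-O-benzyl-4α-hydroxy-3-O-(4-methoxybenzyl)-(−)-epicatechin (2,3-cis, 3,4-cis) | O[C@@H]1c2c(OCc3ccccc3)cc(OCc3ccccc3)cc2O[C@H](c2ccc(OCc3ccccc3)c(OCc3ccccc3)c2)[C@@H]1OCc1ccc(OC)cc1
F4 | step 11 | 8-bromo-5,7,3',4'-tetra-O-benzyl-4α-hydroxy-(−)-epicatechin | O[C@@H]1c2c(OCc3ccccc3)cc(OCc3ccccc3)c(Br)c2O[C@H](c2ccc(OCc3ccccc3)c(OCc3ccccc3)c2)[C@@H]1O
F5 | step 11 | 8-bromo-dodeca-O-benzyl procyanidin C1 (bromine at C8 of the top unit) | O[C@@H]1[C@@H](c2c(OCc3ccccc3)cc(OCc3ccccc3)c3c2O[C@H](c2ccc(OCc4ccccc4)c(OCc4ccccc4)c2)[C@H](O)C3)c2c(OCc3ccccc3)cc(OCc3ccccc3)c([C@H]3c4c(OCc5ccccc5)cc(OCc5ccccc5)c(Br)c4O[C@H](c4ccc(OCc5ccccc5)c(OCc5ccccc5)c4)[C@@H]3O)c2O[C@@H]1c1ccc(OCc2ccccc2)c(OCc2ccccc2)c1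
F6 | step 11 | 8-bromo-dodeca-O-benzyl procyanidin C1 3,3',3''-tris[3,4,5-tris(benzyloxy)benzoate] | O=C(O[C@@H]1[C@@H](c2c(OCc3ccccc3)cc(OCc3ccccc3)c3c2O[C@H](c2ccc(OCc4ccccc4)c(OCc4ccccc4)c2)[C@H](OC(=O)c2cc(OCc4ccccc4)c(OCc4ccccc4)c(OCc4ccccc4)c2)C3)c2c(OCc3ccccc3)cc(OCc3ccccc3)c([C@H]3c4c(OCc5ccccc5)cc(OCc5ccccc5)c(Br)c4O[C@H](c4ccc(OCc5ccccc5)c(OCc5ccccc5)c4)[C@@H]3OC(=O)c3cc(OCc4ccccc4)c(OCc4ccccc4)c(OCc4ccccc4)c3)c2O[C@@H]1c1ccc(OCc2ccccc2)c(OCc2ccccc2)c1)c1cc(OCc2ccccc2)c(OCc2ccccc2)c(OCc2ccccc2)c1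
F7 | step 3 | 2,4-bis(benzyloxy)-6-fluorobenzaldehyde | O=Cc1c(F)cc(OCc2ccccc2)cc1OCc1ccccc1
F8 | step 3 | 1-[2,4-bis(benzyloxy)-6-fluorophenyl]-2-[(4-methoxybenzyl)oxy]ethan-1-ol (racemic) | OC(COCc1ccc(OC)cc1)c1c(F)cc(OCc2ccccc2)cc1OCc1ccccc1
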